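**Plan**

1. The target is a symmetrical, achiral dibenzyl ether. In each ring C1 carries the CH2O link, C2, C3 and C6 carry Br, and C4 and C5 carry OH.
2. Retrosynthesis first removes the six aryl C–Br bonds together with the aromatic unsaturation, back to a saturated ring holding a masked 1,2-dione. It then cuts C4–C5 in both rings, then C1–C2 and C1–C6, which leaves the O(CH2)2 core of 2,5-dihydrofuran.
3. The enabling feature is that C4 and C5, the two oxygen-bearing ring carbons, are neighbours, just as the two ester carbons united by an acyloin condensation are. Before aromatisation the benzylic ether is an ordinary dialkyl ether that sodium leaves alone.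
4. Forward, both chains grow at once from the ether core (ozonolysis/Wittig makes C1–C6, cuprate addition makes C1–C2, a second ozonolysis gives the esters). The two six-membered carbocycles close in one flask in step 4, and bromine then supplies the dione, the aromatic ring and the three bromines of each half.
5. Stereochemistry: the target has none. The two stereocentres formed in step 2 (the future C1 atoms) are left unassigned and disappear in step 5.

Key step: step 4

Remark: compounds 8 to 12 are carried as mixtures of the meso and racemic diastereomers, and but-3-en-1-ylmagnesium bromide is taken as the purchased THF solution.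

**Route**

Step 1
Reactants: 1 2,5-dihydrofuran; 2 methyl (triphenylphosphoranylidene)acetate
Product: 5 dimethyl (2E,2'E)-4,4'-oxybis(but-2-enoate), via 2,5-dihydrofuran ozonide 3 (not isolated), via 2,2'-oxydiacetaldehyde 4 (not isolated)
Conditions: O3, CH2Cl2, −78 °C; PPh3 (1.05 equiv), −78 → 0 °C; then 2 (2.3 equiv), 0 °C → rt
Reagents that add atoms: methyl (triphenylphosphoranylidene)acetate (compound 2), COC(=O)C=P(c1ccccc1)(c1ccccc1)c1ccccc1; ozone, [O-][O+]=O (its oxygen atoms are present in 3 and 4 only and leave as Ph3P=O)
Why: Ozonolysis of the ring alkene in a non-participating solvent stops at the bicyclic ozonide, PPh3 reduces it to the dialdehyde, and the stabilised ylide olefinates both aldehydes in the same flask (ozonolysis followed by double Wittig olefination, E geometry expected from an ester ylide), so that the hydration-prone dialdehyde is never concentrated.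

Step 2
Reactants: 5 dimethyl (2E,2'E)-4,4'-oxybis(but-2-enoate); 6 but-3-en-1-ylmagnesium bromide; 7 chlorotrimethylsilane
Product: 9 dimethyl 3,3'-[oxybis(methylene)]bis(hept-6-enoate), via bis(trimethylsilyl ketene acetal) 8 (not isolated)
Conditions: 6 (2.6 equiv), CuBr·SMe2 (10 mol %), Me3SiCl (3 equiv), DMPU (3 equiv), THF, −78 → −40 °C; then 1 M HCl, 0 °C
Reagents that add atoms: but-3-en-1-ylmagnesium bromide (compound 6), C=CCC[Mg]Br; chlorotrimethylsilane (compound 7), C[Si](C)(C)Cl (silicon is present in 8 only)
Why: Copper-catalysed conjugate addition of a Grignard reagent to an enoate, accelerated by Me3SiCl, which captures each adduct as its silyl ketene acetal so that no metal enolate remains to attack the second enoate across the ether, the acidic work-up returning the esters; the two new stereocentres form without control and are erased in step 5.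

Step 3
Reactants: 9 dimethyl 3,3'-[oxybis(methylene)]bis(hept-6-enoate)
Product: 10 tetramethyl 3,3'-[oxybis(methylene)]bis(hexanedioate)
Conditions: O3, NaOH (2.5 M in MeOH, 10 equiv), CH2Cl2, −78 °C; cold aqueous work-up
Reagents that add atoms: ozone, [O-][O+]=O; methanol, CO
Why: Ozonolysis in methanolic NaOH converts each terminal alkene directly into a methyl ester with loss of the terminal carbon, the carbonyl oxide and aldehyde fragments being taken up by methoxide and oxidised further by ozone, while the methyl esters already present can only exchange methoxide for methoxide.

Step 4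
Reactants: 10 tetramethyl 3,3'-[oxybis(methylene)]bis(hexanedioate); 7 chlorotrimethylsilane
Product: 11 bis{[3,4-bis(trimethylsilyloxy)cyclohex-3-en-1-yl]methyl} ether
Conditions: Na dispersion (8.8 equiv), Me3SiCl (9.5 equiv), toluene, reflux, 10 added over 8 h by syringe pump (high dilution), N2; filtration under N2, evaporation
Reagents that add atoms: chlorotrimethylsilane (compound 7), C[Si](C)(C)Cl
Why: Sodium transfers one electron to each ester carbonyl, the two ketyl radical anions of one hexanedioate unit couple at carbon to form C4–C5, expulsion of two methoxides leaves the 1,2-dione, and two further electrons give the enediolate, which Me3SiCl silylates on both oxygens. The closest known reaction is the acyloin condensation of a 1,6-diester with chlorosilane trapping, here run twice within one molecule. Each ring closes as a six-membered carbocycle by intramolecular reductive coupling of the two ester carbons of one hexanedioate unit, the new bond lying between the two oxygen-bearing carbons. No stereocentre is created, and the two existing ones (C1 of each ring) are untouched and stay a meso/racemic mixture. The selectivity needed is six-ring closure in each half over Dieckmann condensation and over coupling between the halves or between molecules; Me3SiCl removes methoxide as MeOSiMe3 and so closes the Dieckmann path, cross-coupling within the molecule would need nine- to eleven-membered rings, and slow addition at high dilution disfavours oligomers. The only other functional group is the dialkyl ether, which is inert to sodium.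

Step 5
Reactants: 11 bis{[3,4-bis(trimethylsilyloxy)cyclohex-3-en-1-yl]methyl} ether
Product: 13 bis(2,3,6-tribromo-4,5-dihydroxybenzyl) ether, via tetraketone 12 (not isolated)
Conditions: Br2 (2.0 equiv), CH2Cl2, −78 °C; then NaOAc (16 equiv), AcOH (10 vol %), Br2 (8.1 equiv, in portions), 0 → 40 °C, dark; aq. Na2S2O4 work-up
Reagents that add atoms: bromine, BrBr
Why: Bromine first cleaves the silyl enediols to the 1,2-diones (halogenative desilylation of an acyloin bis-silyl ether), then α-brominates their enol forms at C3 and C6, loss of HBr brings each ring to the catechol oxidation level, and electrophilic bromination fills every remaining ring position (bromination–dehydrobromination aromatisation of a cyclohexane-1,2-dione followed by exhaustive bromination of a catechol), so that no regiochemistry has to be controlled because all three free ring carbons end as C–Br, the acetate buffer keeping HBr and Me3SiBr away from the benzylic ether and dithionite returning any o-quinone to the catechol.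

**Compound list**

1 | 2,5-dihydrofuran | C1OCC=C1 | starting material
2 | methyl (triphenylphosphoranylidene)acetate | COC(=O)C=P(c1ccccc1)(c1ccccc1)c1ccccc1 | starting material
3 | 2,5-dihydrofuran ozonide (3,6,7,8-tetraoxabicyclo[3.2.1]octane, meso) | C1OC[C@H]2OO[C@@H]1O2 | intermediate (not isolated)
4 | 2,2'-oxydiacetaldehyde | O=CCOCC=O | intermediate (not isolated)
5 | dimethyl (2E,2'E)-4,4'-oxybis(but-2-enoate) | COC(=O)/C=C/COC/C=C/C(=O)OC | intermediate
6 | but-3-en-1-ylmagnesium bromide | C=CCC[Mg]Br | starting material
7 | chlorotrimethylsilane | C[Si](C)(C)Cl | starting material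
8 | bis(trimethylsilyl ketene acetal) of 9, 3,3'-[oxybis(methylene)]bis(1-methoxy-1-trimethylsilyloxyhepta-1,6-diene) (ketene acetal geometry and two stereocentres unassigned) | COC(O[Si](C)(C)C)=CC(CCC=C)COCC(CCC=C)C=C(OC)O[Si](C)(C)C | intermediate (not isolated)
9 | dimethyl 3,3'-[oxybis(methylene)]bis(hept-6-enoate) (two unassigned stereocentres, meso and racemic forms) | COC(=O)CC(CCC=C)COCC(CCC=C)CC(=O)OC | intermediate
10 | tetramethyl 3,3'-[oxybis(methylene)]bis(hexanedioate) (two unassigned stereocentres, meso and racemic forms) | COC(=O)CCC(CC(=O)OC)COCC(CC(=O)OC)CCC(=O)OC | intermediate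
11 | bis{[3,4-bis(trimethylsilyloxy)cyclohex-3-en-1-yl]methyl} ether (two unassigned stereocentres; cyclohexene locants 3 and 4 are C5 and C4 of the target ring) | C[Si](C)(C)OC1=C(O[Si](C)(C)C)CC(COCC2CCC(O[Si](C)(C)C)=C(O[Si](C)(C)C)C2)CC1 | intermediate
12 | 4,4'-[oxybis(methylene)]bis(cyclohexane-1,2-dione) (tetraketone, drawn in the diketo form; two unassigned stereocentres) | O=C1CCC(COCC2CCC(=O)C(=O)C2)CC1=O | intermediate (not isolated)
13 | bis(2,3,6-tribromo-4,5-dihydroxybenzyl) ether | Oc1c(O)c(Br)c(COCc2c(Br)c(O)c(O)c(Br)c2Br)c(Br)c1Br | target

**Totals**

Total step count: 5. Longest linear sequence: 5 steps (from 2,5-dihydrofuran).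

**Steps most likely to fail**

Step 5. The α-brominated diones may not shed HBr below the temperature at which the benzylic C–O bond of the aromatised product begins to ionise toward a quinone methide (solvolysis by acetic acid or bromide). Excess bromine may also over-oxidise the catechol to the o-quinone. The fallback separates aromatisation from bromination and keeps the catechol silylated until the end. It sets out from 11: Br2 (2.0 equiv) alone in CH2Cl2 at −78 °C gives tetraketone 12, now isolated. Me3SiOTf/Et3N (CH2Cl2, 0 °C) converts 12 into bis{[3,4-bis(trimethylsilyloxy)cyclohexa-2,4-dien-1-yl]methyl} ether F1; each carbonyl can enolise in one direction only, so a single diene results. DDQ (toluene, rt) dehydrogenates the two cyclohexa-1,3-dienes to bis[3,4-bis(trimethylsilyloxy)benzyl] ether F2 under neutral conditions. F2 is then treated with Br2 (6 equiv) and NaOAc in CH2Cl2/AcOH at 0 °C, where the acid cleaves the aryl silyl ethers as bromination proceeds. This returns to the route at 13.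

Step 4. Reductive coupling may occur between chains or between molecules (oligomers), or reduction may be incomplete and leave one half open. The fallback forms the same C4–C5 bonds by pinacol coupling. It sets out from 10: i-Bu2AlH (4.2 equiv, CH2Cl2, −78 °C) gives 3,3'-[oxybis(methylene)]bis(hexanedial) F3. SmI2 (THF, t-BuOH, −78 °C → rt) closes both six-membered rings by intramolecular pinacol coupling of each 1,6-dialdehyde, giving 4,4'-[oxybis(methylene)]bis(cyclohexane-1,2-diol) F4; the diol configuration is irrelevant. Swern oxidation (DMSO, (CF3CO)2O, Et3N, CH2Cl2, −78 °C) gives tetraketone 12, where the route is rejoined at the second stage of step 5.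

Step 2. The enolate of the first adduct may add to the second enoate across the ether (ring closure to a tetrahydropyran) faster than it is silylated, or the Grignard reagent may attack the ester carbonyls. The fallback installs both arms at the branching carbon without any enolate. It sets out from 5: i-Bu2AlH (CH2Cl2, −78 °C) gives (2E,2'E)-4,4'-oxybis(but-2-en-1-ol) F5. Johnson–Claisen rearrangement (MeC(OMe)3, catalytic propanoic acid, 140 °C) gives dimethyl 3,3'-[oxybis(methylene)]bis(pent-4-enoate) F6. Linear-selective methoxycarbonylation of both vinyl groups (Pd(OAc)2, 1,2-bis(di-tert-butylphosphinomethyl)benzene, MeSO3H, CO, MeOH, 80 °C) returns to the route at 10, bypassing 9.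

**Further compounds**

F1 | step 5 | bis{[3,4-bis(trimethylsilyloxy)cyclohexa-2,4-dien-1-yl]methyl} ether (two unassigned stereocentres) | C[Si](C)(C)OC1=CC(COCC2C=C(O[Si](C)(C)C)C(O[Si](C)(C)C)=CC2)CC=C1O[Si](C)(C)C
F2 | step 5 | bis[3,4-bis(trimethylsilyloxy)benzyl] ether | C[Si](C)(C)Oc1ccc(COCc2ccc(O[Si](C)(C)C)c(O[Si](C)(C)C)c2)cc1O[Si](C)(C)C
F3 | step 4 | 3,3'-[oxybis(methylene)]bis(hexanedial) (two unassigned stereocentres) | O=CCCC(CC=O)COCC(CC=O)CCC=O
F4 | step 4 | 4,4'-[oxybis(methylene)]bis(cyclohexane-1,2-diol) (stereocentres unassigned) | OC1CCC(COCC2CCC(O)C(O)C2)CC1O
F5 | step 2 | (2E,2'E)-4,4'-oxybis(but-2-en-1-ol) | OC/C=C/COC/C=C/CO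
F6 | step 2 | dimethyl 3,3'-[oxybis(methylene)]bis(pent-4-enoate) (two unassigned stereocentres) | COC(=O)CC(C=C)COCC(C=C)CC(=O)OC
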